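**Retrosynthetic overview**
1. Target (threo, 7R,8R) ⇐ one hydride operation on the syn (2S,3R) α-aryloxy β-hydroxy ester: the C9 ester becomes CH2OH and the aryl pivalate becomes the free phenol.
2. Both stereocentres (C7, C8) ⇐ one dynamic kinetic asymmetric transfer hydrogenation of the racemic, configurationally labile α-aryloxy β-keto ester.
3. Key disconnection: the C8–O aryl ether bond ⇐ α-chloro β-keto ester (ring A part) + phenoxide of dihydrosinapyl alcohol (ring B part).
4. Ring A β-keto ester ⇐ syringaldehyde pivalate + ethyl diazoacetate (homologation that brings in C8 and C9).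
5. No ring is formed: both benzene rings (ring A, ring B) are bought intact.

Assumption: dihydrosinapyl alcohol is taken as a purchased catalogue compound (otherwise one step from 4-allyl-2,6-dimethoxyphenol by hydroboration–oxidation); the propane chain is numbered C7/C8/C9 as usual for neolignans.

**Route**

Step 1
Reactants: 1 syringaldehyde (4-hydroxy-3,5-dimethoxybenzaldehyde)
Product: 2 4-formyl-2,6-dimethoxyphenyl pivalate
Conditions: PivCl, Et3N, DMAP (cat.), CH2Cl2, 0 °C to rt
Reagents that add atoms: pivaloyl chloride, CC(C)(C)C(=O)Cl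
Why: DMAP-catalysed acylation of the phenol gives a pivalate that survives the Lewis acid, SO2Cl2, K2CO3 and formic acid/amine of steps 2–4 and is removed by the hydride of step 5, so no separate deprotection is needed; no stereocentre.

Step 2
Reactants: 2 4-formyl-2,6-dimethoxyphenyl pivalate
Product: 3 ethyl 3-[3,5-dimethoxy-4-(pivaloyloxy)phenyl]-3-oxopropanoate
Conditions: N2CHCO2Et, SnCl2 (10 mol%), CH2Cl2, rt
Reagents that add atoms: ethyl diazoacetate, CCOC(=O)C=[N+]=[N-]
Why: Roskamp homologation: the SnCl2-activated aldehyde adds ethyl diazoacetate and the diazonium betaine loses N2 with a 1,2-hydride shift to give the β-keto ester directly; no stereocentre.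

Step 3
Reactants: 3 ethyl 3-[3,5-dimethoxy-4-(pivaloyloxy)phenyl]-3-oxopropanoate; 4 dihydrosinapyl alcohol (4-(3-hydroxypropyl)-2,6-dimethoxyphenol)
Product: 6 ethyl 2-[4-(3-hydroxypropyl)-2,6-dimethoxyphenoxy]-3-[3,5-dimethoxy-4-(pivaloyloxy)phenyl]-3-oxopropanoate (racemic), via α-chloro β-keto ester 5 (not isolated)
Conditions: SO2Cl2 (1.05 equiv), CH2Cl2, 0 °C to rt, evaporate; then 4, K2CO3, acetone, 45 °C
Reagents that add atoms: none
Why: The enol of 3 is chlorinated by SO2Cl2 and, after the volatiles are removed, the potassium phenoxide of 4 (K2CO3 deprotonates the phenol but not the aliphatic OH) displaces the doubly carbonyl-activated chloride in a Williamson (SN2) etherification that forms the key C8–O bond; C8 is left racemic and labile on purpose for step 4.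

Step 4
Reactants: 6 ethyl 2-[4-(3-hydroxypropyl)-2,6-dimethoxyphenoxy]-3-[3,5-dimethoxy-4-(pivaloyloxy)phenyl]-3-oxopropanoate
Product: 7 ethyl (2S,3R)-3-hydroxy-2-[4-(3-hydroxypropyl)-2,6-dimethoxyphenoxy]-3-[3,5-dimethoxy-4-(pivaloyloxy)phenyl]propanoate (2,3-syn)
Conditions: RuCl(p-cymene)[(S,S)-TsDPEN] (1 mol%), HCO2H/Et3N (5:2), CH2Cl2, 30 °C
Reagents that add atoms: none
Why: Proposed new method: dynamic kinetic resolution by Noyori–Ikariya asymmetric transfer hydrogenation of an α-aryloxy β-keto ester whose aryloxy group is doubly ortho-substituted (the 8-O-4' neolignan pattern), a substrate type on which this reaction has not been shown; the C8–H flanked by ketone, ester and aryloxy (estimated pKa 10–12) epimerises through the enol in HCO2H/Et3N much faster than hydride transfer, the (S,S)-catalyst delivers hydride through its outer-sphere Ru–H/N–H transition state to the ketone face selected by the CH/π contact between ring A and the p-cymene ligand (the face that gives (S)-1-phenylethanol from acetophenone, here labelled 3R, that is C7 R), and of the two equilibrating C8 epimers the one that places the C8–OAr bond anti to the incoming hydride (Felkin–Anh polar arrangement, no chelation in this metal–ligand bifunctional mechanism) reacts faster, which gives the 2,3-syn (threo) product and sets C8 as 2S (8R after step 5); closest known reaction type: Ru–TsDPEN transfer hydrogenation with dynamic kinetic resolution of α-alkoxy β-keto esters to syn α-alkoxy β-hydroxy esters.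

Step 5
Reactants: 7 ethyl (2S,3R)-3-hydroxy-2-[4-(3-hydroxypropyl)-2,6-dimethoxyphenoxy]-3-[3,5-dimethoxy-4-(pivaloyloxy)phenyl]propanoate
Product: 8 (1R,2R)-1-(4-hydroxy-3,5-dimethoxyphenyl)-2-[4-(3-hydroxypropyl)-2,6-dimethoxyphenoxy]propane-1,3-diol (threo, 7R,8R; the target)
Conditions: LiAlH4 (4 equiv), THF, 0 °C to rt; aq. Rochelle salt work-up
Reagents that add atoms: none
Why: Ester reduction by LiAlH4 turns the ethyl ester into the C9 primary alcohol and cleaves the aryl pivalate in the same operation, faster than enolisation or retro-aldol at 0 °C, and the neutral tartrate work-up avoids acid-induced quinone-methide epimerisation at the p-hydroxybenzylic C7, so both centres are carried through unchanged (the C8 label changes from 2S to 8R only because the ester becomes CH2OH).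

**Compound list**

1 | syringaldehyde (4-hydroxy-3,5-dimethoxybenzaldehyde) | COc1cc(C=O)cc(OC)c1O | starting material
2 | 4-formyl-2,6-dimethoxyphenyl pivalate | COc1cc(C=O)cc(OC)c1OC(=O)C(C)(C)C | intermediate
3 | ethyl 3-[3,5-dimethoxy-4-(pivaloyloxy)phenyl]-3-oxopropanoate | CCOC(=O)CC(=O)c1cc(OC)c(OC(=O)C(C)(C)C)c(OC)c1 | intermediate
4 | dihydrosinapyl alcohol (4-(3-hydroxypropyl)-2,6-dimethoxyphenol) | COc1cc(CCCO)cc(OC)c1O | starting material
5 | ethyl 2-chloro-3-[3,5-dimethoxy-4-(pivaloyloxy)phenyl]-3-oxopropanoate (racemic) | CCOC(=O)C(Cl)C(=O)c1cc(OC)c(OC(=O)C(C)(C)C)c(OC)c1 | intermediate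
6 | ethyl 2-[4-(3-hydroxypropyl)-2,6-dimethoxyphenoxy]-3-[3,5-dimethoxy-4-(pivaloyloxy)phenyl]-3-oxopropanoate (racemic, C2 labile) | CCOC(=O)C(Oc1c(OC)cc(CCCO)cc1OC)C(=O)c1cc(OC)c(OC(=O)C(C)(C)C)c(OC)c1 | intermediate
7 | ethyl (2S,3R)-3-hydroxy-2-[4-(3-hydroxypropyl)-2,6-dimethoxyphenoxy]-3-[3,5-dimethoxy-4-(pivaloyloxy)phenyl]propanoate | COc1cc([C@@H](O)[C@@H](C(=O)OCC)Oc2c(OC)cc(CCCO)cc2OC)cc(OC)c1OC(=O)C(C)(C)C | intermediate
8 | (1R,2R)-1-(4-hydroxy-3,5-dimethoxyphenyl)-2-[4-(3-hydroxypropyl)-2,6-dimethoxyphenoxy]propane-1,3-diol | COc1cc([C@@H](O)[C@@H](CO)Oc2c(OC)cc(CCCO)cc2OC)cc(OC)c1O | target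

**Step count and risks**

Total step count: 5. Longest linear sequence: 5 (1 → 2 → 3 → 6 → 7 → 8).

Three steps most likely to fail:

- **Step 2 (Roskamp homologation of an aryl aldehyde).** Aromatic aldehydes react more slowly than aliphatic ones and can give some aryl migration. The fallback sets out from 2 and comes back to the route at 3. Reformatsky addition (Zn dust, ethyl bromoacetate, THF, reflux) to 2 gives the β-hydroxy ester ethyl 3-[3,5-dimethoxy-4-(pivaloyloxy)phenyl]-3-hydroxypropanoate F1. Its benzylic alcohol is then oxidised with Dess–Martin periodinane (CH2Cl2, rt) to 3.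

- **Step 3 (one-pot chlorination and etherification).** The phenoxide is flanked by two methoxy groups, the chloride 5 is partly tied up as its enolate under K2CO3, and chlorine transfer to the phenoxide or pivaloyl transfer could compete. The fallback forms the same C8–O bond without base by carbene O–H insertion; it sets out from 3 and 4 and comes back at 6. Diazo transfer to 3 (p-acetamidobenzenesulfonyl azide, Et3N, MeCN) gives ethyl 2-diazo-3-[3,5-dimethoxy-4-(pivaloyloxy)phenyl]-3-oxopropanoate F2. Phenol 4 is silylated at the primary hydroxyl (TBSCl, imidazole, CH2Cl2, 0 °C) to 4-[3-(tert-butyldimethylsilyloxy)propyl]-2,6-dimethoxyphenol F3, so that the carbene meets only the phenol O–H. Rh2(OAc)4 (1 mol%, CH2Cl2, 40 °C) inserts the carbene from F2 into the O–H of F3 to give the silyl ether of 6, ethyl 2-{4-[3-(tert-butyldimethylsilyloxy)propyl]-2,6-dimethoxyphenoxy}-3-[3,5-dimethoxy-4-(pivaloyloxy)phenyl]-3-oxopropanoate F4. HF·pyridine (THF, 0 °C) removes the silyl group and returns 6.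

- **Step 4 (the proposed new step).** The bulky aryloxy group may slow hydride transfer, and the syn preference or the rate of C8 epimerisation relative to reduction may be lower than for α-alkoxy substrates, giving low dr or ee. The fallback uses known chemistry (Evans boron syn-aldol of an aryloxyacetyl oxazolidinone); it sets out from 4 and 2 and comes back to the route at 8. Phenol 4 is alkylated with (S)-4-benzyl-3-(chloroacetyl)oxazolidin-2-one (K2CO3, acetone, rt) to the imide (S)-4-benzyl-3-{[4-(3-hydroxypropyl)-2,6-dimethoxyphenoxy]acetyl}oxazolidin-2-one F5. Its dibutylboron Z-enolate (Bu2BOTf 2.2 equiv, iPr2NEt, CH2Cl2, −78 °C; the second equivalent carries the side-chain hydroxyl as its borinate, freed in the H2O2/buffer work-up) adds to aldehyde 2. This gives the syn aldol adduct (S)-4-benzyl-3-{(2S,3R)-3-hydroxy-2-[4-(3-hydroxypropyl)-2,6-dimethoxyphenoxy]-3-[3,5-dimethoxy-4-(pivaloyloxy)phenyl]propanoyl}oxazolidin-2-one F6. LiAlH4 (THF, 0 °C) then cleaves the auxiliary reductively and the pivalate in the same operation and gives 8.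

**Further compounds**

F1 | step 2 | ethyl 3-[3,5-dimethoxy-4-(pivaloyloxy)phenyl]-3-hydroxypropanoate (racemic) | CCOC(=O)CC(O)c1cc(OC)c(OC(=O)C(C)(C)C)c(OC)c1
F2 | step 3 | ethyl 2-diazo-3-[3,5-dimethoxy-4-(pivaloyloxy)phenyl]-3-oxopropanoate | CCOC(=O)C(=[N+]=[N-])C(=O)c1cc(OC)c(OC(=O)C(C)(C)C)c(OC)c1
F3 | step 3 | 4-[3-(tert-butyldimethylsilyloxy)propyl]-2,6-dimethoxyphenol | COc1cc(CCCO[Si](C)(C)C(C)(C)C)cc(OC)c1O
F4 | step 3 | ethyl 2-{4-[3-(tert-butyldimethylsilyloxy)propyl]-2,6-dimethoxyphenoxy}-3-[3,5-dimethoxy-4-(pivaloyloxy)phenyl]-3-oxopropanoate (racemic) | CCOC(=O)C(Oc1c(OC)cc(CCCO[Si](C)(C)C(C)(C)C)cc1OC)C(=O)c1cc(OC)c(OC(=O)C(C)(C)C)c(OC)c1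
F5 | step 4 | (S)-4-benzyl-3-{[4-(3-hydroxypropyl)-2,6-dimethoxyphenoxy]acetyl}oxazolidin-2-one | COc1cc(CCCO)cc(OC)c1OCC(=O)N1[C@@H](Cc2ccccc2)COC1=O
F6 | step 4 | (S)-4-benzyl-3-{(2S,3R)-3-hydroxy-2-[4-(3-hydroxypropyl)-2,6-dimethoxyphenoxy]-3-[3,5-dimethoxy-4-(pivaloyloxy)phenyl]propanoyl}oxazolidin-2-one | COc1cc([C@@H](O)[C@@H](C(=O)N3[C@@H](Cc4ccccc4)COC3=O)Oc2c(OC)cc(CCCO)cc2OC)cc(OC)c1OC(=O)C(C)(C)C
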